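## Retrosynthetic overview

1. The target, (R)-configured at the quaternary epoxide carbon, comes from the same epoxide bis-isobutyrate carrying the phenol as a TIPS ether; the tiglate goes on last by fluoride desilylation and in-flask acylation.
2. Key C–C disconnection: quaternary epoxide carbon–CH2O bond. It is made from a configurationally stable α-lithiated (R)-aryloxirane (a nucleophilic epoxide carbon, normally an electrophilic site) and formaldehyde, with retention; both lithium alkoxides are capped as isobutyrates in the same flask.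
3. The (R)-aryloxirane benzylic alcohol comes from ester reduction of the (R)-epoxy ester, which comes from hydrolytic kinetic resolution of the racemic epoxide (the only stereocentre is set here).
4. The racemic epoxide comes from sulfonium-ylide methylene transfer to the O-silylated aldehyde, made from methyl 4-formyl-3-hydroxybenzoate.
5. Rings: the benzene ring is bought; the oxirane is the only ring formed (step 2) and is carried intact to the end.

Assumption: methyl 4-formyl-3-hydroxybenzoate and tiglic anhydride [(E)-2-methylbut-2-enoic anhydride] are taken as purchasable.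

## Route

Step 1
Reactants: 1 methyl 4-formyl-3-hydroxybenzoate
Product: 2 methyl 4-formyl-3-[(triisopropylsilyl)oxy]benzoate
Conditions: TIPSCl (1.2 equiv), imidazole (2.5 equiv), DMF, rt, 12 h
Reagents that add atoms: chlorotriisopropylsilane, CC(C)[Si](Cl)(C(C)C)C(C)C
Why: Phenol O-silylation (silyl ether protection); the bulky TIPS ether resists the ylide, hydride and organolithium steps and is a poor ortho-director, yet leaves with fluoride at the end; no stereocentre is involved.

Step 2
Reactants: 2 methyl 4-formyl-3-[(triisopropylsilyl)oxy]benzoate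
Product: 3 rac-methyl 4-(oxiran-2-yl)-3-[(triisopropylsilyl)oxy]benzoate
Conditions: Me3S+ I− (1.3 equiv), KN(SiMe3)2 (1.25 equiv), THF, −20 °C; then 2, −20 → 0 °C
Reagents that add atoms: trimethylsulfonium iodide, C[S+](C)C.[I-]
Why: Corey–Chaykovsky epoxidation; dimethylsulfonium methylide adds to the aldehyde much faster than to the conjugated methyl ester and the betaine closes to the terminal oxirane, formed as the racemate.

Step 3
Reactants: 3 rac-methyl 4-(oxiran-2-yl)-3-[(triisopropylsilyl)oxy]benzoate
Product: 4 methyl 4-[(2R)-oxiran-2-yl]-3-[(triisopropylsilyl)oxy]benzoate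
Conditions: (R,R)-(salen)Co(OAc) (1 mol %; trivalent cobalt; salen = N,N′-bis(3,5-di-tert-butylsalicylidene)cyclohexane-1,2-diamine dianion), H2O (0.55 equiv), THF, 0 °C → rt, 16–24 h
Reagents that add atoms: none
Why: Jacobsen hydrolytic kinetic resolution; the (R,R) catalyst hydrolyses the (S)-epoxide of terminal aryl epoxides selectively, so unreacted (R)-4 is recovered in high ee (at most 50 % yield) and the only stereocentre of the route is set here.

Step 4
Reactants: 4 methyl 4-[(2R)-oxiran-2-yl]-3-[(triisopropylsilyl)oxy]benzoate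
Product: 5 {4-[(2R)-oxiran-2-yl]-3-[(triisopropylsilyl)oxy]phenyl}methanol
Conditions: i-Bu2AlH (2.4 equiv), CH2Cl2, −78 °C, 1 h; aq. KNaC4H4O6
Reagents that add atoms: none
Why: Hydride reduction of an ester to the primary alcohol; at −78 °C i-Bu2AlH reduces the benzoate while the terminal epoxide and the aryl silyl ether are left alone, and the stereocentre is not touched.

Step 5
Reactants: 5 {4-[(2R)-oxiran-2-yl]-3-[(triisopropylsilyl)oxy]phenyl}methanol
Product: 8 [(2R)-2-{4-[(2-methylpropanoyloxy)methyl]-2-[(triisopropylsilyl)oxy]phenyl}oxiran-2-yl]methyl 2-methylpropanoate, via dilithiated oxirane 6 (not isolated), via dilithium dialkoxide 7 (not isolated)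
Conditions: s-BuLi (2.3 equiv), TMEDA (3 equiv), THF, −98 °C, 20 min; monomeric CH2O (THF solution from cracked paraformaldehyde, 1.3 equiv), −98 °C, 15 min; (i-PrCO)2O (3.5 equiv), −98 → −20 °C; aq. NaHCO3
Reagents that add atoms: formaldehyde, C=O; isobutyric anhydride, CC(C)C(=O)OC(=O)C(C)C
Why: α-Lithiation and electrophilic trapping of an aryloxirane (oxiranyllithium chemistry, untested on this electron-rich substrate): s-BuLi/TMEDA forms the benzylic lithium alkoxide and then removes the benzylic oxirane C–H to give an oxiranyllithium that is configurationally stable at −98 °C and adds to formaldehyde with retention, so the (R) centre of 5 becomes the quaternary centre, after which both lithium alkoxides are O-acylated by the anhydride in the same flask.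

Step 6
Reactants: 8 [(2R)-2-{4-[(2-methylpropanoyloxy)methyl]-2-[(triisopropylsilyl)oxy]phenyl}oxiran-2-yl]methyl 2-methylpropanoate
Product: 10 [(2R)-2-{4-[(2-methylpropanoyloxy)methyl]-2-[(E)-2-methylbut-2-enoyloxy]phenyl}oxiran-2-yl]methyl 2-methylpropanoate, via cesium phenoxide 9 (not isolated)
Conditions: CsF (1.5 equiv), tiglic anhydride (2.0 equiv), DMF, 0 °C → rt
Reagents that add atoms: tiglic anhydride, C/C=C(\C)C(=O)OC(=O)/C(C)=C/C
Why: Fluoride-induced desilylation with in situ O-acylation (desilylative acylation); fluoride cleaves the aryl O–Si bond and the phenoxide is trapped at once by excess anhydride before it can attack the neighbouring ester or epoxide, the E geometry comes unchanged from the anhydride, and the quaternary stereocentre is not involved.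

## Compound list

1 | methyl 4-formyl-3-hydroxybenzoate | COC(=O)c1ccc(C=O)c(O)c1 | starting material
2 | methyl 4-formyl-3-[(triisopropylsilyl)oxy]benzoate | COC(=O)c1ccc(C=O)c(O[Si](C(C)C)(C(C)C)C(C)C)c1 | intermediate
3 | rac-methyl 4-(oxiran-2-yl)-3-[(triisopropylsilyl)oxy]benzoate (racemate) | COC(=O)c1ccc(C2CO2)c(O[Si](C(C)C)(C(C)C)C(C)C)c1 | intermediate
4 | methyl 4-[(2R)-oxiran-2-yl]-3-[(triisopropylsilyl)oxy]benzoate | CC(C)[Si](C(C)C)(C(C)C)Oc1cc(C(=O)OC)ccc1[C@@H]1CO1 | intermediate
5 | {4-[(2R)-oxiran-2-yl]-3-[(triisopropylsilyl)oxy]phenyl}methanol | CC(C)[Si](C(C)C)(C(C)C)Oc1cc(CO)ccc1[C@@H]1CO1 | intermediate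
6 | lithium {4-[(2R)-2-lithiooxiran-2-yl]-3-[(triisopropylsilyl)oxy]phenyl}methanolate (C-lithiated oxirane, O-lithiated benzylic alcohol) | CC(C)[Si](C(C)C)(C(C)C)Oc1cc(CO[Li])ccc1[C@]1([Li])CO1 | intermediate
7 | dilithium dialkoxide of [(2S)-2-{4-(hydroxymethyl)-2-[(triisopropylsilyl)oxy]phenyl}oxiran-2-yl]methanol | CC(C)[Si](C(C)C)(C(C)C)Oc1cc(CO[Li])ccc1[C@]1(CO[Li])CO1 | intermediate
8 | [(2R)-2-{4-[(2-methylpropanoyloxy)methyl]-2-[(triisopropylsilyl)oxy]phenyl}oxiran-2-yl]methyl 2-methylpropanoate | CC(C)[Si](C(C)C)(C(C)C)Oc1cc(COC(=O)C(C)C)ccc1[C@]1(COC(=O)C(C)C)CO1 | intermediate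
9 | cesium 5-[(2-methylpropanoyloxy)methyl]-2-[(2R)-2-[(2-methylpropanoyloxy)methyl]oxiran-2-yl]phenolate | [Cs+].[O-]c1cc(COC(=O)C(C)C)ccc1[C@]1(COC(=O)C(C)C)CO1 | intermediate
10 | [(2R)-2-{4-[(2-methylpropanoyloxy)methyl]-2-[(E)-2-methylbut-2-enoyloxy]phenyl}oxiran-2-yl]methyl 2-methylpropanoate (CNP0189152.1) | C/C=C(\C)C(=O)Oc1cc(COC(=O)C(C)C)ccc1[C@]1(COC(=O)C(C)C)CO1 | target

Note on descriptors: the spatial arrangement at the epoxide carbon is the same from 4 to 10. The label reads S in 7 (and in the free alcohol F4 below) only because a CH2OLi or CH2OH arm ranks below the ring CH2, whereas the CH2O-acyl arm ranks above it.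

## Summary

Total step count: 6. Longest linear sequence: 6 steps (fully linear from 1).

Steps most likely to fail:

**Step 5 (highest risk).** The electron-rich ortho-silyloxy aryloxirane may lithiate slowly. The oxiranyllithium may decay by carbenoid α-elimination or O→C silyl shift. The ring position between OTIPS and CH2OLi may be metalated, and the benzylic alkoxide can form a hemiacetal with formaldehyde. Fallback: keep a reversed-polarity construction of the same C–C bond but set the stereocentre afterwards. It sets out from 2 and comes back at 8.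
- Thiazolium-carbene-catalysed hydroxymethylation of 2 (3-benzyl-5-(2-hydroxyethyl)-4-methylthiazolium chloride, i-Pr2NEt, paraformaldehyde, THF, 60 °C; the Breslow intermediate acts as acyl anion toward formaldehyde) gives methyl 4-(2-hydroxyacetyl)-3-[(triisopropylsilyl)oxy]benzoate F1.
- Wittig methylenation (Ph3PCH3Br/KOtBu, 2.2 equiv, THF, 0 °C) gives methyl 4-(3-hydroxyprop-1-en-2-yl)-3-[(triisopropylsilyl)oxy]benzoate F2.
- i-Bu2AlH in CH2Cl2 at −78 °C reduces the ester to 2-{4-(hydroxymethyl)-2-[(triisopropylsilyl)oxy]phenyl}prop-2-en-1-ol F3.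
- Sharpless epoxidation of this 2-aryl allylic alcohol (Ti(OiPr)4, L-(+)-diethyl tartrate, t-BuOOH, 4 Å sieves, CH2Cl2, −20 °C) gives [(2S)-2-{4-(hydroxymethyl)-2-[(triisopropylsilyl)oxy]phenyl}oxiran-2-yl]methanol F4. The L-(+)-tartrate choice is by analogy with the sense that gives (S)-2-methylglycidol.
- Double acylation with isobutyric anhydride, Et3N and catalytic DMAP returns to 8.

**Step 6.** The transient phenoxide sits next to an ester (acyl shift) and a tertiary benzylic epoxide (opening), and CsF may cleave the aryl TIPS ether slowly. Fallback: do not generate a phenoxide in the presence of the acyl donor. It sets out from 8 and comes back at 10. Buffered desilylation (Bu4NF/AcOH 1:1, THF, −20 °C) gives the neutral phenol [(2R)-2-{2-hydroxy-4-[(2-methylpropanoyloxy)methyl]phenyl}oxiran-2-yl]methyl 2-methylpropanoate F5. It is used at once in a carbodiimide esterification with tiglic acid (EDC·HCl, catalytic DMAP, CH2Cl2, 0 °C) to give 10.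

**Step 4.** i-Bu2AlH can open the benzylic epoxide reductively. Fallback: reduce the ester before any epoxide exists. It sets out from 2 and comes back at 5.
- Wittig methylenation of 2 (Ph3PCH3Br/KOtBu, THF, 0 °C) gives methyl 4-ethenyl-3-[(triisopropylsilyl)oxy]benzoate F6.
- i-Bu2AlH reduction gives {4-ethenyl-3-[(triisopropylsilyl)oxy]phenyl}methanol F7.
- Buffered epoxidation (mCPBA, NaHCO3, CH2Cl2, 0 °C) gives rac-{4-(oxiran-2-yl)-3-[(triisopropylsilyl)oxy]phenyl}methanol F8.
- Hydrolytic kinetic resolution with the same (R,R)-(salen)Co(OAc) catalyst (trivalent cobalt) and 0.55 equiv H2O leaves 5.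

Further compounds
F1 | step 5 | methyl 4-(2-hydroxyacetyl)-3-[(triisopropylsilyl)oxy]benzoate | COC(=O)c1ccc(C(=O)CO)c(O[Si](C(C)C)(C(C)C)C(C)C)c1
F2 | step 5 | methyl 4-(3-hydroxyprop-1-en-2-yl)-3-[(triisopropylsilyl)oxy]benzoate | COC(=O)c1ccc(C(=C)CO)c(O[Si](C(C)C)(C(C)C)C(C)C)c1
F3 | step 5 | 2-{4-(hydroxymethyl)-2-[(triisopropylsilyl)oxy]phenyl}prop-2-en-1-ol | CC(C)[Si](C(C)C)(C(C)C)Oc1cc(CO)ccc1C(=C)CO
F4 | step 5 | [(2S)-2-{4-(hydroxymethyl)-2-[(triisopropylsilyl)oxy]phenyl}oxiran-2-yl]methanol | CC(C)[Si](C(C)C)(C(C)C)Oc1cc(CO)ccc1[C@]1(CO)CO1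
F5 | step 6 | [(2R)-2-{2-hydroxy-4-[(2-methylpropanoyloxy)methyl]phenyl}oxiran-2-yl]methyl 2-methylpropanoate | Oc1cc(COC(=O)C(C)C)ccc1[C@]1(COC(=O)C(C)C)CO1
F6 | step 4 | methyl 4-ethenyl-3-[(triisopropylsilyl)oxy]benzoate | COC(=O)c1ccc(C=C)c(O[Si](C(C)C)(C(C)C)C(C)C)c1
F7 | step 4 | {4-ethenyl-3-[(triisopropylsilyl)oxy]phenyl}methanol | C=Cc1ccc(CO)cc1O[Si](C(C)C)(C(C)C)C(C)C
F8 | step 4 | rac-{4-(oxiran-2-yl)-3-[(triisopropylsilyl)oxy]phenyl}methanol | OCc1ccc(C2CO2)c(O[Si](C(C)C)(C(C)C)C(C)C)c1
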